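**Retrosynthetic overview**
- The seven-membered ring is opened at its trisubstituted alkene (ring-closing metathesis), giving a cyclopentane with a vinyl carbinol angelate arm and a methallyl carbinol benzoate arm, trans to each other.
- Angelate from the secondary allylic alcohol, made by CBS reduction of a vinyl ketone; benzoate on the aldol hydroxyl; tertiary isopropyl carbinol from organocerium addition to the ring ketone.
- Key disconnection: the bond between the quaternary methyl carbon and the future angelate carbinol carbon. An acryloyl-anion equivalent (metalated methoxyallene) adds 1,4 to 3-methylcyclopent-2-enone under chiral NHC–copper catalysis, and the enolate is trapped in the same flask by 3-methylbut-3-enal.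
- Ring order: the five-membered ring is bought as the enone; the seven-membered ring is closed in the last step.

Assumption: the three starting materials and all reagents are bought as such; the NHC precursor L* = trans-1-(2,6-diethylphenyl)-4,5-diphenyl-3-(2-sulfonatophenyl)-4,5-dihydro-1H-imidazol-3-ium inner salt is used as the enantiomer that gives the (3S) adduct, chosen by trial.

**Step 1**
Reactants: 1 3-methylbut-3-en-1-ol
Product: 2 3-methylbut-3-enal
Conditions: Dess–Martin periodinane, CH2Cl2, 0 °C → rt; filtered and used at once as a solution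
Reagents that add atoms: none
Why: Dess–Martin oxidation of a primary alcohol under non-basic conditions, which keeps the double bond out of conjugation; no stereocentre is formed.

**Step 2**
Reactants: 3 methoxyallene (1-methoxypropa-1,2-diene); 4 3-methylcyclopent-2-en-1-one; 2 3-methylbut-3-enal
Product: 8 (2S,3S)-2-[(1S)-1-hydroxy-3-methylbut-3-en-1-yl]-3-(1-methoxypropa-1,2-dien-1-yl)-3-methylcyclopentan-1-one, via 1-lithio-1-methoxyallene 5 (not isolated), via diisobutyl(1-methoxyallenyl)aluminium 6 (not isolated), via aluminium enolate 7 (not isolated)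
Conditions: 3, n-BuLi, THF, −40 °C; i-Bu2AlCl, −78 °C; then 4, Cu(OTf)2 (5 mol %), L* (6 mol %), THF, −78 → −40 °C; then 2, −78 °C; aq. KNaC4H4O6 work-up
Reagents that add atoms: none
Why: Proposed new method: lithiated methoxyallene is an established acryloyl-anion reagent that reacts through its oxygen-bearing carbon, and after transmetalation to the alane its sp2 C–Al bond should be transferred by the NHC–copper catalyst as in the known copper-catalysed enantioselective conjugate additions of alpha-silyl vinylaluminium reagents to 3-methylcyclopentenone (closest known reaction type), so the acyl-anion carbon bonds to the electrophilic beta-carbon and the ligand sets the quaternary centre (3S); the regiodefined aluminium enolate then adds to aldehyde 2 through a closed six-membered transition state on the face trans to the allenyl group, the E(O) ring enolate giving the anti aldol (2S, carbinol S).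

**Step 3**
Reactants: 8 (2S,3S)-2-[(1S)-1-hydroxy-3-methylbut-3-en-1-yl]-3-(1-methoxypropa-1,2-dien-1-yl)-3-methylcyclopentan-1-one
Product: 9 (1R,2S,3S)-2-[(1S)-1-hydroxy-3-methylbut-3-en-1-yl]-3-(1-methoxypropa-1,2-dien-1-yl)-3-methyl-1-(propan-2-yl)cyclopentan-1-ol
Conditions: i-PrMgCl (3 equiv), anhydrous CeCl3 (3 equiv), THF, −78 → −40 °C; aq. NaHCO3 work-up
Reagents that add atoms: isopropylmagnesium chloride, CC(C)[Mg]Cl
Why: Organocerium (Imamoto) 1,2-addition to an enolisable hindered ketone, the reagent attacking the cyclopentanone face opposite the adjacent chelated hydroxyalkyl arm, so the new tertiary hydroxyl is cis to that arm (1R) while the enol ether and alkenes are untouched.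

**Step 4**
Reactants: 9 (1R,2S,3S)-2-[(1S)-1-hydroxy-3-methylbut-3-en-1-yl]-3-(1-methoxypropa-1,2-dien-1-yl)-3-methyl-1-(propan-2-yl)cyclopentan-1-ol
Product: 11 (1S)-1-[(1S,2R,5S)-2-hydroxy-5-methyl-2-(propan-2-yl)-5-(prop-2-enoyl)cyclopentyl]-3-methylbut-3-en-1-yl benzoate, via allenyl ether benzoate 10 (not isolated)
Conditions: BzCl, Et3N, DMAP (cat.), CH2Cl2, 0 °C → rt; then 1 M aq. H2SO4, THF, 0 °C
Reagents that add atoms: benzoyl chloride, O=C(Cl)c1ccccc1; water, O
Why: Selective acylation of the secondary hydroxyl (the tertiary one is inert), then acid hydrolysis of the 1-alkoxyallene through its oxygen-stabilised allyl cation to the vinyl ketone; no stereocentre is touched.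

**Step 5**
Reactants: 11 (1S)-1-[(1S,2R,5S)-2-hydroxy-5-methyl-2-(propan-2-yl)-5-(prop-2-enoyl)cyclopentyl]-3-methylbut-3-en-1-yl benzoate
Product: 12 (1S)-1-[(1S,2R,5S)-2-hydroxy-5-[(1R)-1-hydroxyprop-2-en-1-yl]-5-methyl-2-(propan-2-yl)cyclopentyl]-3-methylbut-3-en-1-yl benzoate
Conditions: (S)-Me-CBS oxazaborolidine [(3aS)-1-methyl-3,3-diphenyltetrahydro-1H,3H-pyrrolo[1,2-c][1,3,2]oxazaborole] (20 mol %), catecholborane (2.5 equiv), toluene, −78 °C; MeOH quench, pH 7 work-up
Reagents that add atoms: none
Why: Corey–Bakshi–Shibata reduction in which the quaternary carbon acts as the large group, so hydride goes to the face that gives the (R)-carbinol, the same face Felkin–Anh substrate control prefers (hydride anti to the ring CH and past the methyl), and catecholborane at −78 °C reduces 1,2 without touching esters or alkenes.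

**Step 6**
Reactants: 12 (1S)-1-[(1S,2R,5S)-2-hydroxy-5-[(1R)-1-hydroxyprop-2-en-1-yl]-5-methyl-2-(propan-2-yl)cyclopentyl]-3-methylbut-3-en-1-yl benzoate
Product: 13 (1S)-1-[(1S,2R,5S)-2-hydroxy-5-methyl-5-[(1R)-1-{[(2Z)-2-methylbut-2-enoyl]oxy}prop-2-en-1-yl]-2-(propan-2-yl)cyclopentyl]-3-methylbut-3-en-1-yl benzoate
Conditions: angelic acid, 2,4,6-trichlorobenzoyl chloride, Et3N, toluene, rt, 2 h; then 12, 80 °C
Reagents that add atoms: angelic acid [(2Z)-2-methylbut-2-enoic acid], C/C=C(/C)C(=O)O
Why: Yamaguchi-type mixed-anhydride acylation without a nucleophilic catalyst, conditions that keep the Z geometry of the angelate; only the secondary allylic hydroxyl reacts, with retention at the carbinol carbon.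

**Step 7**
Reactants: 13 (1S)-1-[(1S,2R,5S)-2-hydroxy-5-methyl-5-[(1R)-1-{[(2Z)-2-methylbut-2-enoyl]oxy}prop-2-en-1-yl]-2-(propan-2-yl)cyclopentyl]-3-methylbut-3-en-1-yl benzoate
Product: 14 (3R,3aS,4S,8R,8aS)-4-(benzoyloxy)-3-hydroxy-6,8a-dimethyl-3-(propan-2-yl)-1,2,3,3a,4,5,8,8a-octahydroazulen-8-yl (2Z)-2-methylbut-2-enoate
Conditions: second-generation Hoveyda–Grubbs catalyst RuCl2(H2IMes)(=CH–C6H4–2-O-i-Pr) (5 mol %), toluene (2 mM), 80 °C
Reagents that add atoms: none
Why: Ring-closing metathesis between the vinyl group and the 1,1-disubstituted alkene closes the trisubstituted cycloheptene with loss of ethene; no stereocentre is touched, and the trans ring fusion follows from the trans arms set in step 2 (the angelate alkene is too hindered and electron-poor to take part).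

**Compound list**
1 | 3-methylbut-3-en-1-ol | CC(=C)CCO | starting material
2 | 3-methylbut-3-enal | CC(=C)CC=O | intermediate
3 | methoxyallene (1-methoxypropa-1,2-diene) | COC=C=C | starting material
4 | 3-methylcyclopent-2-en-1-one | CC1=CC(=O)CC1 | starting material
5 | (1-methoxypropa-1,2-dien-1-yl)lithium | [Li]C(OC)=C=C | intermediate
6 | diisobutyl(1-methoxypropa-1,2-dien-1-yl)aluminium | COC(=C=C)[Al](CC(C)C)CC(C)C | intermediate
7 | diisobutylaluminium (3S)-3-(1-methoxypropa-1,2-dien-1-yl)-3-methylcyclopent-1-en-1-olate | COC(=C=C)[C@@]1(C)CCC(O[Al](CC(C)C)CC(C)C)=C1 | intermediate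
8 | (2S,3S)-2-[(1S)-1-hydroxy-3-methylbut-3-en-1-yl]-3-(1-methoxypropa-1,2-dien-1-yl)-3-methylcyclopentan-1-one | COC(=C=C)[C@@]1(C)CCC(=O)[C@@H]1[C@@H](O)CC(C)=C | intermediate
9 | (1R,2S,3S)-2-[(1S)-1-hydroxy-3-methylbut-3-en-1-yl]-3-(1-methoxypropa-1,2-dien-1-yl)-3-methyl-1-(propan-2-yl)cyclopentan-1-ol | COC(=C=C)[C@@]1(C)CC[C@@](O)(C(C)C)[C@@H]1[C@@H](O)CC(C)=C | intermediate
10 | (1S)-1-[(1S,2R,5S)-2-hydroxy-5-(1-methoxypropa-1,2-dien-1-yl)-5-methyl-2-(propan-2-yl)cyclopentyl]-3-methylbut-3-en-1-yl benzoate | COC(=C=C)[C@@]1(C)CC[C@@](O)(C(C)C)[C@@H]1[C@@H](OC(=O)c2ccccc2)CC(C)=C | intermediate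
11 | (1S)-1-[(1S,2R,5S)-2-hydroxy-5-methyl-2-(propan-2-yl)-5-(prop-2-enoyl)cyclopentyl]-3-methylbut-3-en-1-yl benzoate | C=CC(=O)[C@@]1(C)CC[C@@](O)(C(C)C)[C@@H]1[C@@H](OC(=O)c2ccccc2)CC(C)=C | intermediate
12 | (1S)-1-[(1S,2R,5S)-2-hydroxy-5-[(1R)-1-hydroxyprop-2-en-1-yl]-5-methyl-2-(propan-2-yl)cyclopentyl]-3-methylbut-3-en-1-yl benzoate | C=C[C@@H](O)[C@@]1(C)CC[C@@](O)(C(C)C)[C@@H]1[C@@H](OC(=O)c2ccccc2)CC(C)=C | intermediate
13 | (1S)-1-[(1S,2R,5S)-2-hydroxy-5-methyl-5-[(1R)-1-{[(2Z)-2-methylbut-2-enoyl]oxy}prop-2-en-1-yl]-2-(propan-2-yl)cyclopentyl]-3-methylbut-3-en-1-yl benzoate | C/C=C(/C)C(=O)O[C@H](C=C)[C@@]1(C)CC[C@@](O)(C(C)C)[C@@H]1[C@@H](OC(=O)c2ccccc2)CC(C)=C | intermediate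
14 | (3R,3aS,4S,8R,8aS)-4-(benzoyloxy)-3-hydroxy-6,8a-dimethyl-3-(propan-2-yl)-1,2,3,3a,4,5,8,8a-octahydroazulen-8-yl (2Z)-2-methylbut-2-enoate | C/C=C(/C)C(=O)O[C@@H]1C=C(C)C[C@H](OC(=O)c2ccccc2)[C@@H]2[C@]1(C)CC[C@@]2(O)C(C)C | target

**Count**
Total steps: 7. Longest linear sequence: 7 (steps 1 to 7 from 3-methylbut-3-en-1-ol; 6 from the enone 4).

**Steps most likely to fail**

Step 2. The allenyl group may be transferred through its far carbon (propargyl-type product), the hindered beta-carbon may not react, or the aldol may show modest face selectivity next to the quaternary centre. The fallback sets out from 3 and comes back at 8. Lithio compound 5 (from 3) is added 1,2 to purchased 3-ethoxycyclopent-2-en-1-one at −78 °C to give 3-ethoxy-1-(1-methoxypropa-1,2-dien-1-yl)cyclopent-2-en-1-ol F1. On pH 5 buffered work-up this loses ethanol by Stork–Danheiser transposition to 3-(1-methoxypropa-1,2-dien-1-yl)cyclopent-2-en-1-one F2, so the same bond is still made by the acyl-anion reagent. The quaternary centre is then created by copper-catalysed enantioselective 1,4-addition of AlMe3 (Cu(OTf)2, a chiral NHC of the same class), which is known to add 1,4 rather than 1,6 to 3-alkenyl cycloalkenones, and the aluminium enolate is trapped with 2 as before to give 8.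

Step 3. The beta-hydroxy ketone may undergo retro-aldol cleavage or enolisation, or the reagent may attack the wrong face. The fallback sets out from 8 and comes back at 9. TESCl and imidazole in DMF give (2S,3S)-3-(1-methoxypropa-1,2-dien-1-yl)-3-methyl-2-[(1S)-3-methyl-1-(triethylsilyloxy)but-3-en-1-yl]cyclopentan-1-one F3, in which no alkoxide sits beta to the ketone and the bulky silyloxy arm shields its own face. Addition of i-PrLi/CeCl3 at −78 °C under steric control gives (1R,2S,3S)-3-(1-methoxypropa-1,2-dien-1-yl)-3-methyl-2-[(1S)-3-methyl-1-(triethylsilyloxy)but-3-en-1-yl]-1-(propan-2-yl)cyclopentan-1-ol F4, and TBAF in THF returns 9.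

Step 6. The angelate may isomerise to the tiglate, or the hindered alcohol next to the quaternary carbon may not acylate. The fallback sets out from 12 and comes back at 13. Esterification with 2-(diphenoxyphosphoryl)propanoic acid (EDC, DMAP, CH2Cl2; no alkene geometry to lose, so forcing conditions are allowed) gives the 2-(diphenoxyphosphoryl)propanoate of 12 at its allylic hydroxyl F5. A Z-selective Horner–Wadsworth–Emmons (Ando) olefination with acetaldehyde (NaH, THF, −78 °C) then builds the angelate double bond in place and gives 13.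

**Further compounds**
F1 | step 2 | 3-ethoxy-1-(1-methoxypropa-1,2-dien-1-yl)cyclopent-2-en-1-ol (racemic) | CCOC1=CC(O)(C(OC)=C=C)CC1
F2 | step 2 | 3-(1-methoxypropa-1,2-dien-1-yl)cyclopent-2-en-1-one | COC(=C=C)C1=CC(=O)CC1
F3 | step 3 | (2S,3S)-3-(1-methoxypropa-1,2-dien-1-yl)-3-methyl-2-[(1S)-3-methyl-1-(triethylsilyloxy)but-3-en-1-yl]cyclopentan-1-one | COC(=C=C)[C@@]1(C)CCC(=O)[C@@H]1[C@@H](O[Si](CC)(CC)CC)CC(C)=C
F4 | step 3 | (1R,2S,3S)-3-(1-methoxypropa-1,2-dien-1-yl)-3-methyl-2-[(1S)-3-methyl-1-(triethylsilyloxy)but-3-en-1-yl]-1-(propan-2-yl)cyclopentan-1-ol | COC(=C=C)[C@@]1(C)CC[C@@](O)(C(C)C)[C@@H]1[C@@H](O[Si](CC)(CC)CC)CC(C)=C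
F5 | step 6 | 2-(diphenoxyphosphoryl)propanoate of 12 at its allylic hydroxyl (mixture at the phosphonate carbon) | CC(C(=O)O[C@H](C=C)[C@@]1(C)CC[C@@](O)(C(C)C)[C@@H]1[C@@H](OC(=O)c2ccccc2)CC(C)=C)P(=O)(Oc2ccccc2)Oc2ccccc2
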